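**Plan**
- Retrosynthesis cuts, in order: the flavanone C2–C1' bond (chromone plus arylboronic acid), the flavone C4a–C5 bond (ring A opened to a ketene chain), the C7–C8 bond (malonyl unit removed from a benzylic carbon), and the pyranone ring (triketone from a diketone dianion and an arylacetic ester).
- Enabling feature: flavone ring A (C4a, C5, C6, C7, C8, C8a) is an acylphloroglucinol ring whose C8 carries the flavanone ring B between the C7 hydroxyl and O1 on C8a. C5–C8 can therefore be unfolded as a β-keto ester chain (C8 methine, C7 ketone, C6 methylene, C5 ester) on C2 of a 6-aryl-4-pyranone, which is flavone ring C.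
- Forward order: the 4-pyranone (flavone ring C) is made first, the chain is attached at its benzylic carbon, thermolysis closes flavone ring A, the bromide becomes a boronic acid, and this adds to a separately made chromone to complete the flavanone.
- The hindered interflavonoid biaryl bond is never made by coupling; it is the aryl–CH2 bond of 2-hydroxyphenylacetic acid throughout.
- The only stereocentre, flavanone C2 (S), is set in the conjugate addition by a palladium catalyst carrying a chiral pyridine–oxazoline ligand; the final deprotection is neutral and should not open the flavanone.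

Key step: step 7

Assumption: the (R)-configured pyridine–oxazoline ligand is taken to deliver the aryl group to the Re face of chromone C2 (the mirror image of the sense in which the (S)-ligand gives (R)-adducts of cyclic enones); if the sense is opposite, the (S)-ligand is used, and the biaryl axis is treated as freely rotating.

**Step 1**
Reactants: 1 4'-(benzyloxy)acetophenone
Product: 2 1-[4-(benzyloxy)phenyl]butane-1,3-dione
Conditions: NaH (2.5 equiv), EtOAc (3 equiv), THF, reflux; then 1 M HCl
Reagents that add atoms: ethyl acetate, CCOC(C)=O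
Why: Crossed Claisen condensation in which the sodium enolate of the aryl methyl ketone is acylated by ethyl acetate and the 1,3-diketone is withdrawn from the equilibrium as its sodium salt.

**Step 2**
Reactants: 3 2-hydroxyphenylacetic acid
Product: 4 2-(5-bromo-2-hydroxyphenyl)acetic acid
Conditions: NBS (1.0 equiv), MeCN, 0 °C to rt
Reagents that add atoms: N-bromosuccinimide, O=C1CCC(=O)N1Br
Why: Electrophilic aromatic bromination directed by the phenol to its free para position, which is the carbon that later becomes C1' of the flavanone ring B.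

**Step 3**
Reactants: 4 2-(5-bromo-2-hydroxyphenyl)acetic acid
Product: 5 benzyl 2-[2-(benzyloxy)-5-bromophenyl]acetate
Conditions: BnBr (2.3 equiv), K2CO3 (3 equiv), DMF, rt to 50 °C
Reagents that add atoms: benzyl bromide, BrCc1ccccc1
Why: Williamson etherification of the phenoxide and O-alkylation of the carboxylate in one operation, the benzyl ester being the acyl donor of the next step.

**Step 4**
Reactants: 2 1-[4-(benzyloxy)phenyl]butane-1,3-dione; 5 benzyl 2-[2-(benzyloxy)-5-bromophenyl]acetate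
Product: 6 1-[4-(benzyloxy)phenyl]-6-[2-(benzyloxy)-5-bromophenyl]hexane-1,3,5-trione
Conditions: 2 (2.2 equiv), LiN(i-Pr)2 (4.5 equiv), THF, –78 to 0 °C; then 5 (1 equiv), –78 to 0 °C; 1 M HCl
Reagents that add atoms: none
Why: Claisen-type acylation of a β-diketone dianion at its terminal carbon by an ester, with the dianion in excess because both the triketone formed and the arylacetic ester are proton sources.

**Step 5**
Reactants: 6 1-[4-(benzyloxy)phenyl]-6-[2-(benzyloxy)-5-bromophenyl]hexane-1,3,5-trione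
Product: 7 2-[2-(benzyloxy)-5-bromobenzyl]-6-[4-(benzyloxy)phenyl]-4H-pyran-4-one
Conditions: CF3CO2H/CH2Cl2 (1:4), rt
Reagents that add atoms: none
Why: Acid-catalysed cyclodehydration of a 1,3,5-triketone, in which the enol oxygen of one terminal carbonyl adds to the other and water is lost; either direction gives the same 4-pyranone and aryl benzyl ethers should survive the acid at room temperature.

**Step 6**
Reactants: 7 2-[2-(benzyloxy)-5-bromobenzyl]-6-[4-(benzyloxy)phenyl]-4H-pyran-4-one
Product: 8 tert-butyl 4-[2-(benzyloxy)-5-bromophenyl]-4-{6-[4-(benzyloxy)phenyl]-4-oxo-4H-pyran-2-yl}-3-oxobutanoate (racemic, enolisable methine)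
Conditions: LiN(SiMe3)2 (2.2 equiv), THF, –78 °C; then t-BuO2CCH2COCl (1.3 equiv, made beforehand in CH2Cl2 at 0 °C from mono-tert-butyl malonate and 1-chloro-N,N,2-trimethylprop-1-en-1-amine), –78 to –30 °C; AcOH
Reagents that add atoms: tert-butyl 3-chloro-3-oxopropanoate, CC(C)(C)OC(=O)CC(=O)Cl (made in the flask from mono-tert-butyl malonate, CC(C)(C)OC(=O)CC(=O)O)
Why: Claisen-type C-acylation of the lateral carbanion of a 2-alkyl-4-pyranone (benzylic and vinylogous to the ring carbonyl) by an acid chloride, in which the second equivalent of base takes up the more acidic product and any tert-butoxycarbonylketene formed by deprotonation of the chloride is captured by the same carbanion to give the same enolate.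

**Step 7**
Reactants: 8 tert-butyl 4-[2-(benzyloxy)-5-bromophenyl]-4-{6-[4-(benzyloxy)phenyl]-4-oxo-4H-pyran-2-yl}-3-oxobutanoate
Product: 12 8-[2-(benzyloxy)-5-bromophenyl]-2-[4-(benzyloxy)phenyl]-5,7-dihydroxy-4H-chromen-4-one, via acylketene 9 (not isolated), via dienylketene 10 (not isolated), via 4a-H dienone 11 (not isolated)
Conditions: xylenes (0.005 M), 140 °C, N2
Reagents that add atoms: none
Why: Proposed new method: at 140 °C the tert-butyl β-keto ester should lose tert-butanol through its enol in a six-membered transition state to give acylketene 9, whose ketone enolises toward the doubly activated methine (flavone C8) to give dienylketene 10, in which the pyranone C2=C3 bond (flavone C8a=C4a) is the terminal double bond. Thermal disrotatory six-electron electrocyclisation then joins the ketene carbon (flavone C5) to pyranone C3 (flavone C4a), and tautomerisation of dienone 11 gives the 5,7-dihydroxyflavone with ring B already on C8. The closest known reactions are the thermolysis of tert-butyl β-keto esters or dioxinones to acylketenes and the dienylketene electrocyclisation that ends the Danheiser benzannulation and the cyclobutenone-based phenol annulations, but a 4-pyranone double bond has not served as the terminal two-electron component. The one ring formed, flavone ring A, closes in a 6π-electrocyclic mode that is equivalent in outcome to a 6-endo C-acylation of the pyranone enol-ether carbon. No stereocentre is created, and the racemic methine of 8 becomes the aromatic C8. The step needs closure onto pyranone C3 in preference to the bromoaryl ring and to ketene dimerisation: pyranone C3 is the nucleophilic β-carbon of a vinylogous ester whose use costs little aromatic stabilisation, the only free ortho position of the aryl ring is unactivated and flanked by bromine, high dilution disfavours dimerisation, and since the pyranone oxygen is already O1 no 6-aryl isomer can arise.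

**Step 8**
Reactants: 12 8-[2-(benzyloxy)-5-bromophenyl]-2-[4-(benzyloxy)phenyl]-5,7-dihydroxy-4H-chromen-4-one
Product: 13 5,7-bis(benzyloxy)-8-[2-(benzyloxy)-5-bromophenyl]-2-[4-(benzyloxy)phenyl]-4H-chromen-4-one
Conditions: BnBr (3 equiv), K2CO3 (4 equiv), DMF, 70 °C
Reagents that add atoms: benzyl bromide, BrCc1ccccc1
Why: Williamson etherification of both phenols, the hydrogen-bonded 5-hydroxyl needing warm DMF and an excess of base and halide.

**Step 9**
Reactants: 13 5,7-bis(benzyloxy)-8-[2-(benzyloxy)-5-bromophenyl]-2-[4-(benzyloxy)phenyl]-4H-chromen-4-one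
Product: 14 {4-(benzyloxy)-3-[5,7-bis(benzyloxy)-2-(4-(benzyloxy)phenyl)-4-oxo-4H-chromen-8-yl]phenyl}boronic acid
Conditions: B2(OH)4 (3 equiv), KOAc (3 equiv), chloro(2-dicyclohexylphosphino-2',4',6'-triisopropyl-1,1'-biphenyl)[2-(2'-amino-1,1'-biphenyl)]palladium (2 mol %), XPhos (4 mol %), EtOH/THF, 80 °C
Reagents that add atoms: tetrahydroxydiboron, OB(O)B(O)O
Why: Miyaura borylation with tetrahydroxydiboron, in which oxidative addition of the aryl bromide to zerovalent palladium, acetate-assisted transmetalation from boron and reductive elimination should give the free boronic acid directly while the flavone and the benzyl ethers stay untouched.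

**Step 10**
Reactants: 15 2',6'-dihydroxy-4'-methoxyacetophenone
Product: 16 1-[2-(benzyloxy)-6-hydroxy-4-methoxyphenyl]ethan-1-one
Conditions: BnBr (1.05 equiv), K2CO3 (1.2 equiv), acetone, reflux
Reagents that add atoms: benzyl bromide, BrCc1ccccc1
Why: Williamson mono-etherification, since after the first alkylation the remaining phenol is held in a hydrogen bond to the ketone and should not be alkylated by K2CO3 in acetone.

**Step 11**
Reactants: 16 1-[2-(benzyloxy)-6-hydroxy-4-methoxyphenyl]ethan-1-one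
Product: 18 5-(benzyloxy)-7-methoxy-4H-chromen-4-one, via enaminone 17 (not isolated)
Conditions: Me2NCH(OMe)2 (3 equiv), toluene, 100 °C; concentrate; conc. HCl, CH2Cl2, rt
Reagents that add atoms: N,N-dimethylformamide dimethyl acetal, COC(OC)N(C)C
Why: Enaminone chromone synthesis, in which condensation of the methyl ketone with the amide acetal is followed by acid-promoted conjugate addition of the phenol and loss of dimethylamine to close the pyranone ring.

**Step 12**
Reactants: 14 {4-(benzyloxy)-3-[5,7-bis(benzyloxy)-2-(4-(benzyloxy)phenyl)-4-oxo-4H-chromen-8-yl]phenyl}boronic acid; 18 5-(benzyloxy)-7-methoxy-4H-chromen-4-one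
Product: 19 (2S)-5-(benzyloxy)-2-{4-(benzyloxy)-3-[5,7-bis(benzyloxy)-2-(4-(benzyloxy)phenyl)-4-oxo-4H-chromen-8-yl]phenyl}-7-methoxy-2,3-dihydro-4H-chromen-4-one
Conditions: 18 (2 equiv), Pd(OCOCF3)2 (10 mol %), (R)-4-tert-butyl-2-(pyridin-2-yl)-4,5-dihydrooxazole (12 mol %), NH4PF6 (30 mol %), H2O (5 equiv), ClCH2CH2Cl, 60 °C
Reagents that add atoms: none
Why: Enantioselective 1,4-addition of an arylboronic acid to a chromone catalysed by cationic divalent palladium with a pyridine–oxazoline ligand (transmetalation, enantiodetermining insertion of the chromone C2=C3 bond into the aryl–palladium bond, protonolysis of the palladium enolate by water), in which the tert-butyl group of the (R)-ligand should direct the unhindered aryl group to the Re face of C2 and so set the (2S) centre.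

**Step 13**
Reactants: 19 (2S)-5-(benzyloxy)-2-{4-(benzyloxy)-3-[5,7-bis(benzyloxy)-2-(4-(benzyloxy)phenyl)-4-oxo-4H-chromen-8-yl]phenyl}-7-methoxy-2,3-dihydro-4H-chromen-4-one
Product: 20 8-{2-hydroxy-5-[(2S)-5-hydroxy-7-methoxy-4-oxo-3,4-dihydro-2H-chromen-2-yl]phenyl}-5,7-dihydroxy-2-(4-hydroxyphenyl)-4H-chromen-4-one (CNP0107492.1)
Conditions: H2 (1 atm), Pd/C (10 wt % palladium on carbon), THF/MeOH, rt
Reagents that add atoms: none
Why: Catalytic hydrogenolysis of the five benzyl ethers under neutral conditions, which should leave the methyl ether, the flavone double bond and the base-labile C2 stereocentre of the flavanone unchanged.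

**Compound list**
1 | 4'-(benzyloxy)acetophenone | CC(=O)c1ccc(OCc2ccccc2)cc1 | starting material
2 | 1-[4-(benzyloxy)phenyl]butane-1,3-dione | CC(=O)CC(=O)c1ccc(OCc2ccccc2)cc1 | intermediate
3 | 2-hydroxyphenylacetic acid | OC(=O)Cc1ccccc1O | starting material
4 | 2-(5-bromo-2-hydroxyphenyl)acetic acid | OC(=O)Cc1cc(Br)ccc1O | intermediate
5 | benzyl 2-[2-(benzyloxy)-5-bromophenyl]acetate | O=C(Cc1cc(Br)ccc1OCc1ccccc1)OCc1ccccc1 | intermediate
6 | 1-[4-(benzyloxy)phenyl]-6-[2-(benzyloxy)-5-bromophenyl]hexane-1,3,5-trione | O=C(CC(=O)CC(=O)Cc1cc(Br)ccc1OCc1ccccc1)c1ccc(OCc2ccccc2)cc1 | intermediate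
7 | 2-[2-(benzyloxy)-5-bromobenzyl]-6-[4-(benzyloxy)phenyl]-4H-pyran-4-one | O=c1cc(Cc2cc(Br)ccc2OCc2ccccc2)oc(-c2ccc(OCc3ccccc3)cc2)c1 | intermediate
8 | tert-butyl 4-[2-(benzyloxy)-5-bromophenyl]-4-{6-[4-(benzyloxy)phenyl]-4-oxo-4H-pyran-2-yl}-3-oxobutanoate (racemic) | CC(C)(C)OC(=O)CC(=O)C(c1cc(Br)ccc1OCc1ccccc1)c1cc(=O)cc(-c2ccc(OCc3ccccc3)cc2)o1 | intermediate
9 | 4-[2-(benzyloxy)-5-bromophenyl]-4-{6-[4-(benzyloxy)phenyl]-4-oxo-4H-pyran-2-yl}but-1-ene-1,3-dione (acylketene) | O=C=CC(=O)C(c1cc(Br)ccc1OCc1ccccc1)c1cc(=O)cc(-c2ccc(OCc3ccccc3)cc2)o1 | intermediate (not isolated)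
10 | 4-[2-(benzyloxy)-5-bromophenyl]-4-{6-[4-(benzyloxy)phenyl]-4-oxo-4H-pyran-2-yl}-3-hydroxybuta-1,3-dien-1-one (dienylketene, ketene arm cis to the pyranone) | O=C=C/C(O)=C(/c1cc(Br)ccc1OCc1ccccc1)c1cc(=O)cc(-c2ccc(OCc3ccccc3)cc2)o1 | intermediate (not isolated)
11 | 8-[2-(benzyloxy)-5-bromophenyl]-2-[4-(benzyloxy)phenyl]-7-hydroxy-4aH-chromene-4,5-dione (4a-H dienone, racemic) | O=C1C=C(O)C(c2cc(Br)ccc2OCc2ccccc2)=C2OC(c3ccc(OCc4ccccc4)cc3)=CC(=O)C12 | intermediate (not isolated)
12 | 8-[2-(benzyloxy)-5-bromophenyl]-2-[4-(benzyloxy)phenyl]-5,7-dihydroxy-4H-chromen-4-one | O=c1cc(-c2ccc(OCc3ccccc3)cc2)oc2c(-c3cc(Br)ccc3OCc3ccccc3)c(O)cc(O)c12 | intermediate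
13 | 5,7-bis(benzyloxy)-8-[2-(benzyloxy)-5-bromophenyl]-2-[4-(benzyloxy)phenyl]-4H-chromen-4-one | O=c1cc(-c2ccc(OCc3ccccc3)cc2)oc2c(-c3cc(Br)ccc3OCc3ccccc3)c(OCc3ccccc3)cc(OCc3ccccc3)c12 | intermediate
14 | {4-(benzyloxy)-3-[5,7-bis(benzyloxy)-2-(4-(benzyloxy)phenyl)-4-oxo-4H-chromen-8-yl]phenyl}boronic acid | O=c1cc(-c2ccc(OCc3ccccc3)cc2)oc2c(-c3cc(B(O)O)ccc3OCc3ccccc3)c(OCc3ccccc3)cc(OCc3ccccc3)c12 | intermediate
15 | 2',6'-dihydroxy-4'-methoxyacetophenone | CC(=O)c1c(O)cc(OC)cc1O | starting material
16 | 1-[2-(benzyloxy)-6-hydroxy-4-methoxyphenyl]ethan-1-one | CC(=O)c1c(O)cc(OC)cc1OCc1ccccc1 | intermediate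
17 | (E)-1-[2-(benzyloxy)-6-hydroxy-4-methoxyphenyl]-3-(dimethylamino)prop-2-en-1-one (enaminone) | CN(C)/C=C/C(=O)c1c(O)cc(OC)cc1OCc1ccccc1 | intermediate (not isolated)
18 | 5-(benzyloxy)-7-methoxy-4H-chromen-4-one | COc1cc(OCc2ccccc2)c2c(c1)occc2=O | intermediate
19 | (2S)-5-(benzyloxy)-2-{4-(benzyloxy)-3-[5,7-bis(benzyloxy)-2-(4-(benzyloxy)phenyl)-4-oxo-4H-chromen-8-yl]phenyl}-7-methoxy-2,3-dihydro-4H-chromen-4-one | COc1cc(OCc6ccccc6)c2c(c1)O[C@H](c1ccc(OCc6ccccc6)c(-c3c(OCc6ccccc6)cc(OCc6ccccc6)c4c(=O)cc(-c5ccc(OCc6ccccc6)cc5)oc34)c1)CC2=O | intermediate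
20 | 8-{2-hydroxy-5-[(2S)-5-hydroxy-7-methoxy-4-oxo-3,4-dihydro-2H-chromen-2-yl]phenyl}-5,7-dihydroxy-2-(4-hydroxyphenyl)-4H-chromen-4-one | COc1cc(O)c2c(c1)O[C@H](c1ccc(O)c(-c3c(O)cc(O)c4c(=O)cc(-c5ccc(O)cc5)oc34)c1)CC2=O | target

**Step count**
Total steps: 13. Longest linear sequence: 10 steps (3 → 4 → 5 → 6 → 7 → 8 → 12 → 13 → 14 → 19 → 20; steps 2–9, 12 and 13).

**Steps most likely to fail**

1. Step 7 (proposed new method). The acylketene may be consumed by dimerisation, or by re-addition of the liberated tert-butanol, faster than it enolises and cyclises, or closure may occur onto the bromoaryl ring. The fallback builds the flavone first and makes the biaryl bond by cross-coupling; it sets out from 1 and returns at 13, so step 8 is bypassed as well. Ketone 1 is carboxylated with diethyl carbonate and NaH to ethyl 3-[4-(benzyloxy)phenyl]-3-oxopropanoate F1. F1 is heated neat with phloroglucinol at about 240 °C (Mentzer pyrone synthesis) to give 2-[4-(benzyloxy)phenyl]-5,7-dihydroxy-4H-chromen-4-one F2. Benzylation with BnBr and K2CO3 in DMF gives 5,7-bis(benzyloxy)-2-[4-(benzyloxy)phenyl]-4H-chromen-4-one F3. Iodination with benzyltrimethylammonium dichloroiodate, which 5,7-dialkoxyflavones take at C8, gives 5,7-bis(benzyloxy)-2-[4-(benzyloxy)phenyl]-8-iodo-4H-chromen-4-one F4. Suzuki–Miyaura coupling of F4 at its carbon–iodine bond with commercial [2-(benzyloxy)-5-bromophenyl]boronic acid (Pd(PPh3)4, Na2CO3, DME/H2O, 80 °C) should then give 13 with the bromide intact.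

2. Step 6. Proton transfer from the malonyl chloride to the carbanion and O-acylation of the ambident anion may outrun C-acylation and return 7. The fallback adds the chain as one carbon and then two; it sets out from 7 and returns at 8. The lithium carbanion of 7 (LiN(SiMe3)2, THF, –78 °C) is carboxylated with CO2 and worked up cold to give 2-[2-(benzyloxy)-5-bromophenyl]-2-{6-[4-(benzyloxy)phenyl]-4-oxo-4H-pyran-2-yl}acetic acid F5. Without heating, F5 is activated with 1,1'-carbonyldiimidazole in THF and treated with Mg(O2CCH2CO2t-Bu)2 at rt (Masamune–Brooks decarboxylative Claisen homologation) to give 8.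

3. Step 12. Insertion of the electron-rich 5,7-dioxygenated chromone may be slower than protodeboronation of 14, or facial discrimination may be incomplete. The fallback closes the flavanone from a chalcone and takes the stereocentre from a resolution; it sets out from 13 (with 16) and returns at 19. Reductive carbonylation of 13 (CO 1 atm, HCO2Na, PdCl2(PPh3)2, DMF, 100 °C) gives 4-(benzyloxy)-3-{5,7-bis(benzyloxy)-2-[4-(benzyloxy)phenyl]-4-oxo-4H-chromen-8-yl}benzaldehyde F6. Claisen–Schmidt condensation of F6 with acetophenone 16 (KOH, EtOH/THF, rt) gives (E)-1-[2-(benzyloxy)-6-hydroxy-4-methoxyphenyl]-3-(4-(benzyloxy)-3-{5,7-bis(benzyloxy)-2-[4-(benzyloxy)phenyl]-4-oxo-4H-chromen-8-yl}phenyl)prop-2-en-1-one F7. Oxa-Michael cyclisation (NaOAc, EtOH, reflux) gives racemic 5-(benzyloxy)-2-{4-(benzyloxy)-3-[5,7-bis(benzyloxy)-2-(4-(benzyloxy)phenyl)-4-oxo-4H-chromen-8-yl]phenyl}-7-methoxy-2,3-dihydro-4H-chromen-4-one F8. Preparative HPLC on a chiral stationary phase should deliver 19 and set aside the (2R)-enantiomer of 19 F9.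

**Further compounds**
F1 | step 7 | ethyl 3-[4-(benzyloxy)phenyl]-3-oxopropanoate | CCOC(=O)CC(=O)c1ccc(OCc2ccccc2)cc1
F2 | step 7 | 2-[4-(benzyloxy)phenyl]-5,7-dihydroxy-4H-chromen-4-one | O=c1cc(-c2ccc(OCc3ccccc3)cc2)oc2cc(O)cc(O)c12
F3 | step 7 | 5,7-bis(benzyloxy)-2-[4-(benzyloxy)phenyl]-4H-chromen-4-one | O=c1cc(-c2ccc(OCc3ccccc3)cc2)oc2cc(OCc3ccccc3)cc(OCc3ccccc3)c12
F4 | step 7 | 5,7-bis(benzyloxy)-2-[4-(benzyloxy)phenyl]-8-iodo-4H-chromen-4-one | O=c1cc(-c2ccc(OCc3ccccc3)cc2)oc2c(I)c(OCc3ccccc3)cc(OCc3ccccc3)c12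
F5 | step 6 | 2-[2-(benzyloxy)-5-bromophenyl]-2-{6-[4-(benzyloxy)phenyl]-4-oxo-4H-pyran-2-yl}acetic acid (racemic) | OC(=O)C(c1cc(Br)ccc1OCc1ccccc1)c1cc(=O)cc(-c2ccc(OCc3ccccc3)cc2)o1
F6 | step 12 | 4-(benzyloxy)-3-{5,7-bis(benzyloxy)-2-[4-(benzyloxy)phenyl]-4-oxo-4H-chromen-8-yl}benzaldehyde | O=Cc1ccc(OCc2ccccc2)c(-c2c(OCc3ccccc3)cc(OCc3ccccc3)c3c(=O)cc(-c4ccc(OCc5ccccc5)cc4)oc23)c1
F7 | step 12 | (E)-1-[2-(benzyloxy)-6-hydroxy-4-methoxyphenyl]-3-(4-(benzyloxy)-3-{5,7-bis(benzyloxy)-2-[4-(benzyloxy)phenyl]-4-oxo-4H-chromen-8-yl}phenyl)prop-2-en-1-one | COc1cc(O)c(C(=O)/C=C/c2ccc(OCc3ccccc3)c(-c3c(OCc4ccccc4)cc(OCc4ccccc4)c4c(=O)cc(-c5ccc(OCc6ccccc6)cc5)oc34)c2)c(OCc2ccccc2)c1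
F8 | step 12 | racemic 5-(benzyloxy)-2-{4-(benzyloxy)-3-[5,7-bis(benzyloxy)-2-(4-(benzyloxy)phenyl)-4-oxo-4H-chromen-8-yl]phenyl}-7-methoxy-2,3-dihydro-4H-chromen-4-one | COc1cc(OCc6ccccc6)c2c(c1)OC(c1ccc(OCc6ccccc6)c(-c3c(OCc6ccccc6)cc(OCc6ccccc6)c4c(=O)cc(-c5ccc(OCc6ccccc6)cc5)oc34)c1)CC2=O
F9 | step 12 | (2R)-enantiomer of 19 | COc1cc(OCc6ccccc6)c2c(c1)O[C@@H](c1ccc(OCc6ccccc6)c(-c3c(OCc6ccccc6)cc(OCc6ccccc6)c4c(=O)cc(-c5ccc(OCc6ccccc6)cc5)oc34)c1)CC2=O
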